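**Plan**
- Retrosynthesis: cut the C8 ester, then the lactone (O6–C12 and C11–C12, alkynol carbonylation), then C11≡C13 (one-carbon homologation), then re-join O2–C11 and C2–C11 (Baeyer–Villiger in reverse), and finally cut C2–C3 and C6–C7.
- Enabling feature: C2 (carbinol) and C7 (bearing C11) are 1,6 across the ten-membered ring. Bridging them by C11 as a ketone gives a bicyclo[4.4.1]undecan-11-one whose seven-membered ring C11/C2/C1/C10/C9/C8/C7 is 4-methyltropone and whose C3–C6 bridge is a 1-oxygenated isoprenoid diene.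
- Forward: tropone + silyl dienol ether close the ten-membered ring as the periphery of the bicycle; C8 is oxygenated on the bicycle; the bridge is excised; the monocycle is then corrected at C2/C6, acylated at O8 and lactonised last.
- Stereochemistry: the cycloaddition fixes C2/C6/C7 (relative) and both Z ring olefins; C8 comes from convex-face borylcupration; absolute configuration from a lipase resolution; C2 and C6 are inverted by a double Mitsunobu reaction; the side chain comes from a Sharpless epoxidation.

Key step: step 5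

Remarks on the chemistry
- Atom numbers are those of the target: ring C1–C10 (C1=C10, C4=C5; O on C2, C6, C8), C11 on C7, C12 lactone carbonyl, C13 methylene, C14/C15 the methyls on C10/C4. β is the ring face carrying C11 at C7, α the other face.
- Compounds 3 and 7–9 are racemic; the SMILES of 7–9 show the enantiomer carried on after step 7. Lactol 14 is an anomeric mixture (C11 undefined).
- Assumption: the lipase follows the usual secondary-alcohol rule (fast enantiomer 8R). If the preference were reversed, the unreacted alcohol of step 7 would go directly into step 9.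

**Step 1**
Reactants: 1 4-methylanisole
Product: 2 1-methoxy-4-methylcyclohexa-1,4-diene
Conditions: Li, NH3(l), t-BuOH, THF, −78 → −33 °C
Reagents that add atoms: none
Why: Birch reduction of an anisole leaves the methoxy- and alkyl-bearing carbons olefinic and gives the 2,5-dihydro isomer.

**Step 2**
Reactants: 2 1-methoxy-4-methylcyclohexa-1,4-diene
Product: 3 7,7-dichloro-1-methoxy-4-methylbicyclo[4.1.0]hept-3-ene
Conditions: CHCl3, KOt-Bu, pentane, −20 → 0 °C
Reagents that add atoms: chloroform, ClC(Cl)Cl
Why: Electrophilic dichlorocarbene cyclopropanates the more electron-rich enol-ether double bond (gem-dihalocyclopropanation), as in the classical anisole-to-tropone sequence.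

**Step 3**
Reactants: 3 7,7-dichloro-1-methoxy-4-methylbicyclo[4.1.0]hept-3-ene
Product: 4 4-methyltropone
Conditions: AgNO3, acetone/H2O, reflux; NaHCO3 work-up
Reagents that add atoms: water, O
Why: Silver-assisted cyclopropyl-to-allyl cation ring opening expands the ring, and loss of HCl with hydrolysis of the methyl enol ether aromatises it to the tropone (Birch-type dihalocarbene ring expansion, known for 4-alkyltropones).

**Step 4**
Reactants: 5 3-methylbut-2-enal
Product: 6 (E)-3-methyl-1-(triethylsilyloxy)buta-1,3-diene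
Conditions: Et3SiOTf, Et3N, Et2O, 0 °C → rt
Reagents that add atoms: triethylsilyl trifluoromethanesulfonate, CC[Si](CC)(CC)OS(=O)(=O)C(F)(F)F
Why: O-silylation of the enal and γ-deprotonation of a methyl group give the silyl dienol ether, E at the enol double bond from the s-trans enal.

**Step 5 (key step)**
Reactants: 4 4-methyltropone; 6 (E)-3-methyl-1-(triethylsilyloxy)buta-1,3-diene
Product: 7 exo adduct, rac-3,9-dimethyl-7-(triethylsilyloxy)bicyclo[4.4.1]undeca-2,4,8-trien-11-one (C11 ketone bridging C2 and C7; OSiEt3 on C6 syn to the bridge)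
Conditions: toluene, BHT (cat.), sealed tube, 110 °C
Reagents that add atoms: none
Why: The step is a concerted, thermally allowed [π6s+π4s] cycloaddition in which the tropone reacts through its two α-carbons (C2, C7) and the s-cis dienol ether through its termini (C3, C6); the closest known reaction is the thermal tropone–diene [6+4] addition of 1-oxygenated butadienes. Both σ-bonds form in one intermolecular annulation, closing the cycloheptenone ring C11–C2–C3–C4–C5–C6–C7 and with it the ten-membered periphery C1–C10 by two-bond cycloaddition onto the existing seven-membered ring. C2 and C7 are set by suprafacial addition to one face of the planar tropone (bridge necessarily cis), and C6 by the E enol ether together with the exo transition state, which places OSiEt3 syn to the C11 bridge; C4=C5 and C1=C10 must be cis because each lies in a seven-membered ring. Periselectivity over [4+2] and [8+2] rests on the large LUMO coefficients at the tropone α-carbons and the electron-rich diene, and exo selectivity on the repulsive secondary overlap of the endo array, both general for tropone. The needed regiochemistry (C3 to C2, C6 to C7) is the weakest point: the more nucleophilic CH2 terminus should bond in advance to C2, the α-carbon whose attack puts no charge on methyl-bearing C10, but the bias is modest and the regioisomer is to be removed by chromatography.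

**Step 6**
Reactants: 7 exo adduct
Product: 9 rac-5-hydroxy-3,9-dimethyl-7-(triethylsilyloxy)bicyclo[4.4.1]undeca-2,8-dien-11-one (8β-OH, C9 now CH2), via C8 pinacolboronate 8 (not isolated)
Conditions: CuCl (5 mol %), Xantphos (5 mol %), NaOt-Bu (10 mol %), B2pin2, MeOH, THF, 0 °C → rt; then NaBO3·4H2O, THF/H2O, rt
Reagents that add atoms: bis(pinacolato)diboron, CC1(C)OB(OC1(C)C)B1OC(C)(C)C(C)(C)O1 (boron of 8); sodium perborate, [Na+].[Na+].O[B-]1(O)OO[B-](O)(O)OO1 (oxygen of 9)
Why: Copper-catalysed borylcupration/protonation of a cyclic 1,3-diene (formal 1,2-hydroboration) puts boron on the diene terminus C8 of the less substituted C8=C9 bond and copper on allylic C9, which methanol protonates; Cu–B adds to the open face anti to the C3–C6 bridge, perborate oxidises C–B with retention, and the hindered ketone and the isolated C4=C5 olefin are not touched.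

**Step 7**
Reactants: 9 racemic 8β-alcohol
Product: 10 (8R)-acetate of 9
Conditions: lipase PS (immobilised), vinyl acetate, MTBE, 30 °C, to about half conversion; (8S)-alcohol removed by chromatography
Reagents that add atoms: vinyl acetate, C=COC(C)=O
Why: Lipase-catalysed kinetic resolution by transesterification; with the branched C7 as large and C9H2 as medium substituent, the empirical rule makes the needed (8R)-alcohol the fast-reacting enantiomer.

**Step 8**
Reactants: 10 (8R)-acetate
Product: 11 (8R)-alcohol (single enantiomer of 9)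
Conditions: lipase PS, n-BuOH, MTBE, 40 °C
Reagents that add atoms: none
Why: Enzymatic alcoholysis removes the acetyl group without base (no retro-aldol of the β-hydroxy ketone) and a second enantioselective pass should raise the ee.

**Step 9**
Reactants: 11 (8R)-alcohol
Product: 12 5-(tert-butyldimethylsilyloxy)-3,9-dimethyl-7-(triethylsilyloxy)bicyclo[4.4.1]undeca-2,8-dien-11-one
Conditions: TBSOTf, 2,6-lutidine, CH2Cl2, −78 → 0 °C
Reagents that add atoms: tert-butyldimethylsilyl trifluoromethanesulfonate, CC(C)(C)[Si](C)(C)OS(=O)(=O)C(F)(F)F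
Why: Silyl triflate/lutidine silylation of a hindered secondary alcohol; the bridgehead-flanked ketone cannot form a silyl enol ether readily.

**Step 10**
Reactants: 12 bis-silyl ether ketone
Product: 13 5-(tert-butyldimethylsilyloxy)-3,9-dimethyl-7-(triethylsilyloxy)-11-oxabicyclo[4.4.2]dodeca-2,8-dien-12-one (lactone O2–C11(=O)–C7, O2 β)
Conditions: Me3SiOOSiMe3, SnCl4/trans-cyclohexane-1,2-diamine (cat.), 4 Å MS, CH2Cl2, −20 °C
Reagents that add atoms: bis(trimethylsilyl) peroxide, C[Si](C)(C)OO[Si](C)(C)C
Why: Baeyer–Villiger oxidation with silyl peroxide/Lewis acid, a protocol that spares C=C bonds and is used for β,γ-unsaturated ketones; allylic C2 migrates with retention in preference to C7, which is deactivated by two β-silyloxy groups.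

**Step 11**
Reactants: 13 bridged lactone
Product: 14 lactol, 5-(tert-butyldimethylsilyloxy)-3,9-dimethyl-7-(triethylsilyloxy)-11-oxabicyclo[4.4.2]dodeca-2,8-dien-12-ol (in equilibrium with the 2-hydroxy C11 aldehyde)
Conditions: DIBAL-H (1.2 equiv), CH2Cl2, −78 °C; Rochelle salt
Reagents that add atoms: none
Why: Low-temperature DIBAL-H reduction stops at the tetrahedral aluminate, giving the lactol; silyl ethers and olefins are inert.

**Step 12**
Reactants: 14 lactol
Product: 15 (1(10)Z,4Z)-7β-ethynyl-8β-(tert-butyldimethylsilyloxy)-6β-(triethylsilyloxy)-4,10-dimethylcyclodeca-1(10),4-dien-2β-ol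
Conditions: MeC(O)C(N2)P(O)(OMe)2, K2CO3, MeOH, 0 °C → rt
Reagents that add atoms: dimethyl (1-diazo-2-oxopropyl)phosphonate, CC(=O)C(=[N+]=[N-])P(=O)(OC)OC
Why: Ohira–Bestmann (Seyferth–Gilbert) homologation of the open aldehyde form of the lactol adds C13 and frees O2–H; both β-oxygens are silyl ethers, so the carbonate conditions should not epimerise or eliminate at C7.

**Step 13**
Reactants: 15 alkynyl alcohol
Product: 16 (1(10)Z,4Z)-7β-ethynyl-8β-(tert-butyldimethylsilyloxy)-4,10-dimethylcyclodeca-1(10),4-diene-2β,6β-diol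
Conditions: PPTS (cat.), MeOH, 0 °C
Reagents that add atoms: none
Why: Mild acid methanolysis removes a secondary triethylsilyl ether much faster than a secondary tert-butyldimethylsilyl ether.

**Step 14**
Reactants: 16 2β,6β-diol
Product: 17 2α,6α-bis(chloroacetate), (1(10)Z,4Z)-7β-ethynyl-8β-(tert-butyldimethylsilyloxy)-4,10-dimethylcyclodeca-1(10),4-diene-2α,6α-diyl bis(chloroacetate)
Conditions: PPh3, DIAD, ClCH2CO2H, toluene, 0 °C → rt
Reagents that add atoms: chloroacetic acid, OC(=O)CCl
Why: Double Mitsunobu reaction, SN2 with inversion at both allylic carbinols (C2 and C6); chloroacetic acid is the acidic partner of choice for hindered alcohols, and SN2′ would have to occur at the fully substituted C10 or C4.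

**Step 15**
Reactants: 17 bis(chloroacetate) silyl ether
Product: 18 (1(10)Z,4Z)-7β-ethynyl-8β-hydroxy-4,10-dimethylcyclodeca-1(10),4-diene-2α,6α-diyl bis(chloroacetate)
Conditions: HF·pyridine, pyridine, THF, 0 °C → rt
Reagents that add atoms: none
Why: Buffered fluoride cleaves the silyl ether under conditions that leave chloroacetates and the alkyne intact and do not promote acyl migration.

**Step 16**
Reactants: 19 angelic acid
Product: 20 (Z)-2-methylbut-2-en-1-ol
Conditions: LiAlH4, Et2O, 0 °C → rt
Reagents that add atoms: none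
Why: Hydride reduction of the unsaturated acid is a 1,2-reduction and keeps the Z geometry.

**Step 17**
Reactants: 20 (Z)-2-methylbut-2-en-1-ol
Product: 21 [(2S,3R)-2,3-dimethyloxiran-2-yl]methanol
Conditions: Ti(Oi-Pr)4 (cat.), L-(+)-DIPT (cat.), t-BuOOH, 4 Å MS, CH2Cl2, −20 °C
Reagents that add atoms: tert-butyl hydroperoxide, CC(C)(C)OO
Why: Sharpless asymmetric epoxidation; L-(+)-tartrate delivers oxygen to the same face that gives (2S,3S)-epoxy alcohols from E-allylic alcohols, here the (2S,3R) product, and syn addition keeps the two methyls trans.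

**Step 18**
Reactants: 21 epoxy alcohol
Product: 22 (2R,3R)-2,3-dimethyloxirane-2-carboxylic acid (epoxyangelic acid)
Conditions: RuCl3·xH2O (cat.), NaIO4, CCl4/MeCN/H2O, rt
Reagents that add atoms: water, O
Why: RuO4-catalysed oxidation of a primary epoxy alcohol to the glycidic acid leaves the epoxide and both stereocentres untouched (the C2 descriptor changes only through CIP priorities).

**Step 19**
Reactants: 18 8β-alcohol; 22 epoxyangelic acid
Product: 24 8β-[(2R,3R)-2,3-dimethyloxirane-2-carbonyloxy] 2α,6α-bis(chloroacetate), via mixed anhydride 23 (not isolated)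
Conditions: 22, 2,4,6-Cl3C6H2COCl, Et3N, THF, rt; then 18, DMAP, toluene, 0 °C → rt
Reagents that add atoms: 2,4,6-trichlorobenzoyl chloride, O=C(Cl)c1c(Cl)cc(Cl)cc1Cl (in 23 only)
Why: Yamaguchi esterification couples an α-quaternary acid with a hindered secondary alcohol without acid that would open the epoxide; short contact with DMAP at low temperature limits attack on the chloroacetates.

**Step 20**
Reactants: 24 triester
Product: 25 (1(10)Z,4Z)-7β-ethynyl-2α,6α-dihydroxy-4,10-dimethylcyclodeca-1(10),4-dien-8β-yl (2R,3R)-2,3-dimethyloxirane-2-carboxylate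
Conditions: K2CO3 (0.3 equiv), MeOH, −10 °C
Reagents that add atoms: none
Why: Chloroacetates undergo methanolysis orders of magnitude faster than an α-quaternary ester on a hindered carbinol, so both are removed selectively.

**Step 21**
Reactants: 25 diol alkyne
Product: 26 target
Conditions: PdI2 (5 mol %), PBu3 (10 mol %), CO (7 atm), MeCN, 70 °C
Reagents that add atoms: carbon monoxide, [C-]#[O+]
Why: Palladium-catalysed cyclocarbonylation of a 3-butyn-1-ol: the alkoxycarbonyl-palladium formed from O6–H adds across C11≡C13 in the Markovnikov sense and protonolysis gives the α-methylene-γ-lactone with retention at C6 (trans-fused, since O6 is α and C11 β); O2–H cannot reach C12 and the neutral medium spares the epoxy ester.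

**Compound list**
1 | 4-methylanisole | COc1ccc(C)cc1 | starting material
2 | 1-methoxy-4-methylcyclohexa-1,4-diene | COC1=CCC(C)=CC1 | intermediate
3 | 7,7-dichloro-1-methoxy-4-methylbicyclo[4.1.0]hept-3-ene (racemic, cis-fused) | COC12CC=C(C)CC1C2(Cl)Cl | intermediate
4 | 4-methyltropone | O=C1C=CC(C)=CC=C1 | intermediate
5 | 3-methylbut-2-enal | CC(C)=CC=O | starting material
6 | (E)-3-methyl-1-(triethylsilyloxy)buta-1,3-diene | C=C(C)/C=C/O[Si](CC)(CC)CC | intermediate
7 | exo adduct, rac-3,9-dimethyl-7-(triethylsilyloxy)bicyclo[4.4.1]undeca-2,4,8-trien-11-one | O=C1[C@H]2/C=C(/C)\C=C/[C@@H]1[C@@H](O[Si](CC)(CC)CC)/C=C(/C)C2 | intermediate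
8 | rac-C8 pinacolboronate of the adduct (boron 8β) | O=C1[C@H]2/C=C(/C)C[C@@H](B3OC(C)(C)C(C)(C)O3)[C@@H]1[C@@H](O[Si](CC)(CC)CC)/C=C(/C)C2 | intermediate (not isolated)
9 | rac-5-hydroxy-3,9-dimethyl-7-(triethylsilyloxy)bicyclo[4.4.1]undeca-2,8-dien-11-one (8β-OH) | O=C1[C@H]2/C=C(/C)C[C@@H](O)[C@@H]1[C@@H](O[Si](CC)(CC)CC)/C=C(/C)C2 | intermediate
10 | (8R)-acetate of 9 | O=C1[C@H]2/C=C(/C)C[C@@H](OC(C)=O)[C@@H]1[C@@H](O[Si](CC)(CC)CC)/C=C(/C)C2 | intermediate
11 | (8R)-alcohol, single enantiomer of 9 | O=C1[C@H]2/C=C(/C)C[C@@H](O)[C@@H]1[C@@H](O[Si](CC)(CC)CC)/C=C(/C)C2 | intermediate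
12 | 8β-OTBS, 6β-OTES bicyclic ketone | O=C1[C@H]2/C=C(/C)C[C@@H](O[Si](C)(C)C(C)(C)C)[C@@H]1[C@@H](O[Si](CC)(CC)CC)/C=C(/C)C2 | intermediate
13 | bridged lactone (11-oxabicyclo[4.4.2]dodeca-2,8-dien-12-one) | O=C1O[C@H]2/C=C(/C)C[C@@H](O[Si](C)(C)C(C)(C)C)[C@@H]1[C@@H](O[Si](CC)(CC)CC)/C=C(/C)C2 | intermediate
14 | bridged lactol (anomeric mixture) | OC1O[C@H]2/C=C(/C)C[C@@H](O[Si](C)(C)C(C)(C)C)[C@@H]1[C@@H](O[Si](CC)(CC)CC)/C=C(/C)C2 | intermediate
15 | 7β-ethynyl-8β-OTBS-6β-OTES-cyclodecadien-2β-ol | O[C@H]1/C=C(/C)C[C@@H](O[Si](C)(C)C(C)(C)C)[C@@H](C#C)[C@@H](O[Si](CC)(CC)CC)/C=C(/C)C1 | intermediate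
16 | 7β-ethynyl-8β-OTBS-cyclodecadiene-2β,6β-diol | O[C@H]1/C=C(/C)C[C@@H](O[Si](C)(C)C(C)(C)C)[C@@H](C#C)[C@@H](O)/C=C(/C)C1 | intermediate
17 | 2α,6α-bis(chloroacetate), 8β-OTBS | ClCC(=O)O[C@@H]1/C=C(/C)C[C@@H](O[Si](C)(C)C(C)(C)C)[C@@H](C#C)[C@H](OC(=O)CCl)/C=C(/C)C1 | intermediate
18 | 2α,6α-bis(chloroacetate), 8β-OH | ClCC(=O)O[C@@H]1/C=C(/C)C[C@@H](O)[C@@H](C#C)[C@H](OC(=O)CCl)/C=C(/C)C1 | intermediate
19 | angelic acid | C/C=C(/C)C(=O)O | starting material
20 | (Z)-2-methylbut-2-en-1-ol | C/C=C(/C)CO | intermediate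
21 | [(2S,3R)-2,3-dimethyloxiran-2-yl]methanol | OC[C@]1(C)O[C@@H]1C | intermediate
22 | (2R,3R)-2,3-dimethyloxirane-2-carboxylic acid | OC(=O)[C@]1(C)O[C@@H]1C | intermediate
23 | mixed anhydride of 22 with 2,4,6-trichlorobenzoic acid | O=C(OC(=O)c1c(Cl)cc(Cl)cc1Cl)[C@]1(C)O[C@@H]1C | intermediate (not isolated)
24 | 8β-epoxyangelate 2α,6α-bis(chloroacetate) | ClCC(=O)O[C@@H]1/C=C(/C)C[C@@H](OC(=O)[C@]2(C)O[C@@H]2C)[C@@H](C#C)[C@H](OC(=O)CCl)/C=C(/C)C1 | intermediate
25 | 8β-epoxyangelate 2α,6α-diol alkyne | O[C@@H]1/C=C(/C)C[C@@H](OC(=O)[C@]2(C)O[C@@H]2C)[C@@H](C#C)[C@H](O)/C=C(/C)C1 | intermediate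
26 | target | C=C1C(=O)O[C@@H]2/C=C(/C)C[C@H](O)/C=C(/C)C[C@@H](OC(=O)[C@]3(C)O[C@@H]3C)[C@@H]12 | target

**Totals**
Total step count: 21. Longest linear sequence: 17 steps (1 → 26 through steps 1–3, 5–15 and 19–21); steps 4 and 16–18 are side branches.

**Steps most likely to fail**

1. Step 6. The allylcopper formed by borylcupration may be protonated at its far end (C1), giving the 1,4-adduct with the olefin moved to C9=C10, or the boryl unit may add to the ketone.
Fallback, from 7 back to 9: dye-sensitised photooxygenation (O2, TPP, hν, CH2Cl2, −30 °C) would add singlet oxygen across C8 and C1 from the open face to give the 8,1-endoperoxide F1. Triethylamine (Kornblum–DeLaMare) is expected to remove the more accessible C1–H and give the 8β-hydroxy-9-en-1-one F2. Tosylhydrazine condenses at the enone carbonyl (the bridge ketone is far more hindered) to the tosylhydrazone F3. Catecholborane, then NaOAc·3H2O at reflux, reduces F3 to the allylic diazene, whose retro-ene loss of N2 delivers hydrogen to C9 and re-forms C1=C10, giving 9.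

2. Step 14. At the hindered C6 carbinol the oxyphosphonium ion may eliminate to a diene or ionise (allylic, transannular participation), so that substitution is incomplete or not stereospecific.
Fallback, from 16 back to 17: sulfonylation (ClCH2SO2Cl, pyridine, 0 °C) gives the 2β,6β-bis(chloromethanesulfonate) F4. Caesium acetate/18-crown-6 in toluene displaces both with inversion to the 2α,6α-diacetate F5. K2CO3/MeOH liberates the 2α,6α-diol F6, and chloroacetic anhydride/pyridine returns 17.

3. Step 21. Carbonylation may stall through catalyst deactivation or alkyne dimerisation, or the phosphine/iodide may attack the epoxy ester at 70 °C.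
Fallback, from 25 to 26: molybdenum-catalysed hydrostannation (Mo(CO)3(CNt-Bu)3, Bu3SnH, THF, 55 °C) should give the internal (C11) vinylstannane F7. Iodine at 0 °C gives the 11-iodoalkene F8. Pd(PPh3)4, CO (1 atm), K2CO3, THF then closes the lactone by carbonylative trapping of O6–H at room temperature, giving 26.

**Further compounds**
F1 | step 6 | rac-8,1-endoperoxide of adduct 7 (O–O on the convex face) | O=C1[C@H]2[C@H]3OO[C@H](C=C3C)[C@@H]1[C@@H](O[Si](CC)(CC)CC)/C=C(/C)C2
F2 | step 6 | rac-8β-hydroxy-9-en-1-one (bridge ketone retained) | O=C1[C@H]2C(=O)/C(C)=C\[C@@H](O)[C@@H]1[C@@H](O[Si](CC)(CC)CC)/C=C(/C)C2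
F3 | step 6 | C1 tosylhydrazone of F2 | O=C1[C@H]2C(=NNS(=O)(=O)c3ccc(C)cc3)/C(C)=C\[C@@H](O)[C@@H]1[C@@H](O[Si](CC)(CC)CC)/C=C(/C)C2
F4 | step 14 | 2β,6β-bis(chloromethanesulfonate) of 16 | ClCS(=O)(=O)O[C@H]1/C=C(/C)C[C@@H](O[Si](C)(C)C(C)(C)C)[C@@H](C#C)[C@@H](OS(=O)(=O)CCl)/C=C(/C)C1
F5 | step 14 | 2α,6α-diacetate | CC(=O)O[C@@H]1/C=C(/C)C[C@@H](O[Si](C)(C)C(C)(C)C)[C@@H](C#C)[C@H](OC(C)=O)/C=C(/C)C1
F6 | step 14 | 2α,6α-diol, 8β-OTBS | O[C@@H]1/C=C(/C)C[C@@H](O[Si](C)(C)C(C)(C)C)[C@@H](C#C)[C@H](O)/C=C(/C)C1
F7 | step 21 | C11 tributylstannyl alkene from 25 | O[C@@H]1/C=C(/C)C[C@@H](OC(=O)[C@]2(C)O[C@@H]2C)[C@@H](C(=C)[Sn](CCCC)(CCCC)CCCC)[C@H](O)/C=C(/C)C1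
F8 | step 21 | C11 iodoalkene | O[C@@H]1/C=C(/C)C[C@@H](OC(=O)[C@]2(C)O[C@@H]2C)[C@@H](C(I)=C)[C@H](O)/C=C(/C)C1
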